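Time this flask by L. From 2.00 h to 8.00 h, the fraction of L left gives a lifetime of 4.68 h in maple and 4.78 h in birch, although birch was charged with 2.26 times the L. Take the mean as the first-order lifetime of L, the time that cuts the fraction left by a factor e: 4.73 h.

| flask | L | Z | remark | time |
|---|---|---|---|---|
| maple | 0.027 M | 0.082 M | run made earlier |  |
| birch | 0.061 M | 0.082 M | run made earlier |  |
| flask | 0.041 M | 0.0820 M |  | 10 h |

| run | time / h | G / % | L / % |
|---|---|---|---|
| maple | 1.50 | 3.3 | 72.0 |
| maple | 2.00 | 4.4 | 64.8 |
| maple | 3.00 | 7.4 | 52.8 |
| maple | 4.00 | 10.6 | 43.2 |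
| maple | 6.00 | 12.5 | 28.2 |
| maple | 8.00 | 12.6 | 18.0 |
| birch | 1.50 | 2.0 | 72.3 |
| birch | 2.00 | 4.1 | 66.6 |
| birch | 3.00 | 6.8 | 53.0 |
| birch | 4.00 | 8.7 | 43.7 |
| birch | 6.00 | 10.4 | 28.4 |
| birch | 8.00 | 10.4 | 19.0 |

(each reading ± 0.5 percentage points)



- the moment within 10 h at which there is most G
- the amount of G, in percent of the L charged, at that time

Your zero of the scale is the symmetric chain, L to G and G onward at equal pace, which peaks at one lifetime with 36.8 % of the charge as G. Both runs sit later and lower. Maple's G reads 12.5 % and 12.6 % at 6.00 h and 8.00 h, and birch's reads 10.4 % at both, so I place the top between these times: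

lifetimes: 1.27 to 1.69, midpoint 7.00 h

That midpoint is the weak link, since it treats the hump as even. A hump that falls more slowly than it rises tops out before the midpoint of two equal readings, so I move to two half-lives of L, where a quarter of L is left:

my time: two half-lives of L = 6.56 h

my height, interpolated by charge between the last G readings: 11.7 %

The forecast, made separately, says 7 h and 12 %, a later time than mine, and its ground is: “A higher L charge lowers the yield but doesn't noticeably shift the peak time”.

The flask peaks at 6.50 h with 11.7 %, and the forecast held. In this flask G stays close to that peak from 5.05 h to 8.31 h, a span that holds both the forecast's time and mine. The peak stands at 1.37 lifetimes, where the lifetime gives 25.3 % of L left; the flask has 25.5 %.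

    D + X ⇌ G (K = 8.10 /M, k = 18.0 /M/h)
    Z → X (k = 0.250 /h)
    L → D (k = 0.210 /h)
    G → J (k = 0.420 /h)
    2 D → Q (k = 2.50 /M/h)

Now take the neighbour flask charged with 0.21 M of Z. The lifetime gives 12.1 % of L left at 10 h. The computed neighbour has 12.2 %, with a best G of 18.6 %.

(All runs were computed with made-up constants; the scatter is artificial.)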